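Friday's flask ended with a leftover: starting material stayed near 43.5% while target levelled at 55.6%. Its charge of partner, 0.23 M against 0.41 M of starting material, leaves room for 56.1% of target, if each species is used once per target.

| setting | Friday's | Sunday's | Thursday's | red | ochre |
|---|---|---|---|---|---|
| starting material | 0.41 M | 0.41 M | 0.41 M | 0.41 M | 0.41 M |
| partner | 0.23 M | 0.90 M | 0.451 M | 0.451 M | 0.451 M |
| second reagent | 0.389 M | 0.389 M | 0.389 M | 0.389 M | 0.389 M |
| third reagent | 0.41 M (fed, over 15 s) | 0.41 M (fed, over 15 s) | 0.61 M (fed, over 15 s) | 0.410 M (fed, over 15 s) | 0.410 M (fed, over 15 s) |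
| temperature | −35 °C | −24 °C | −35 °C |  |  |
| remark | run made earlier | run made earlier | run made earlier | at −40 °C until 15 s, from then on at −20 °C | at −40 °C throughout |
| time |  |  |  | 15 min | 15 min |

- Friday's (time / min: target / %, starting material / %): 1.00: 3.6, 52.3; 3.00: 25.3, 44.1; 5.00: 38.2, 44.0; 8.00: 48.1, 42.8; 10.0: 51.6, 42.4; 15.0: 54.7, 43.9; 20.0: 55.6, 43.5
- Sunday's (time / min: target / %, starting material / %): 0.417: 11.6, 1.3; 1.33: 45.3, 0; 2.50: 65.7, 1.2; 4.00: 74.3, 0.4; 5.00: 78.3, 0; 6.00: 83.0, 0.6; 10.0: 89.0, 0.2
- Thursday's (time / min: target / %, starting material / %): 1.50: 22.0, 16.6; 5.00: 66.5, 1.9; 8.00: 79.8, 1.2; 12.0: 85.5, 0.9; 20.0: 91.2, 0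

(each reading ± 1 percentage point)

- a reading or a percentage of target counts all its forms, free or not

* the winner by amount of target, in percent of the starting material charged; "neither" if no more than 2 percentage points parts them (red / ochre / neither)
* how much target is there at the end, in percent of the starting material charged: red
* how much target is there at the end, in percent of the starting material charged: ochre

Red and ochre share one ceiling, 94.9%: the smallest charge, that of the limiting reagent, divided by the charge of starting material. In both flasks the smallest charge is second reagent, 0.389 M. I took the ceiling as where red and ochre end, so what remained was how fast each approaches it.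

I read the time scales from the fastest up. The feed of third reagent took 15 s, shorter than the half-life of starting material, which I read from Thursday's first reading, taking the fall as first-order, as about 0.579 min. So I counted the feed as instantaneous. At that reading Thursday's flask held 61.4% of the starting material charged as neither starting material nor target, so I supposed that something stands between them. Then I turned to the rise of target. Sunday's flask has the same ceiling, and its gap below the ceiling fell from 29 percentage points at 2.50 min to 5.9 points at 10.0 min, roughly as one over time.

Red warms after 15 s to −20 °C, near Sunday's −24 °C, though it holds 0.451 M of partner against Sunday's 0.90 M; as a rough estimate I stretched Sunday's gap to 15 min and got 91.0% for red. Ochre stays at −40 °C, colder than Thursday's −35 °C, with 0.410 M of third reagent against 0.61 M. By judgement I let its 15 min stand for Thursday's 5.00 min to 8.00 min, which gives 66.5% to 79.8%.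

The forecast said red, with 92% for red, above my estimate, and 70% for ochre, inside my band. It too spoke of “a cap from second reagent”.

The flasks gave 92.1% for red and 72.8% for ochre, so red won. Left until 150 min, red held 94.9% and ochre 94.4%. Measured from the ceiling, the gap at 15 min was 2.8 points in red and 22 points in ochre.

    starting material + partner → intermediate A (k = 0.0724 M⁻¹ s⁻¹, Ea = 43.0 kJ mol⁻¹)
    second reagent + intermediate A → intermediate B (k = 0.0349 M⁻¹ s⁻¹, Ea = 50.0 kJ mol⁻¹)
    third reagent + intermediate B → target (k = 0.0146 M⁻¹ s⁻¹, Ea = 35.0 kJ mol⁻¹)
    crystals ⇌ target, rate k4*(cs4 - [target]) while solid is left; crystals form when [target] > cs4 (solubility = 5.40 mM, k = 0.151 s⁻¹)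
    (constants at −40 °C)

Now take red with partner cut to 0.11 M. The ceiling moves to 26.8%, set by partner. That flask gave 26.8% of target, with 73.2% as starting material left over.

(All runs were generated by integration on assumed constants.)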